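**Strategy.** Atom labels: the six-membered ring runs C1 (holding the side chain), C2 (methylene), C3–C4 (epoxide; C4 methylated), C5–C6 (angelate-bearing); in the chain C7 carries the exocyclic methylene C14, C8 the acetate and C9–C11 the prenyl end. The plan cuts C7–C8 and C8–C14: the allylic unit C14=C7–C8(O) on ring carbon C1 is traced back to a cyclopropanol composed of C7, C8 and C14. A single titanium-mediated union of a C1 vinyl group with a prenyl ester makes both bonds and the three-membered ring; palladium then cleaves C8–C14 to unveil the methylene ketone. The precursor is the all-cis 1-vinyl-4-methylcyclohex-3-ene-5,6-diol acetonide.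

Key step: step 6

Remark on the chemistry: cyclopropanol 12 is expected as two cis-dialkyl diastereomers (the C7/C8 pair in either sense relative to C1); both are carried on together because step 7 erases C7 and C8, and the SMILES of 12 shows one of them. The enantiomeric purity set in step 2 should be raised by recrystallising diol 6 if needed; the reagent-controlled reduction in step 8 should also turn residual minor enantiomer into a separable diastereomer.

Step 1
Reactants: 1 (E)-4-acetoxy-2-methylbut-2-enal
Product: 2 (1E,3E)-2-methylbuta-1,3-diene-1,4-diyl diacetate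
Conditions: isopropenyl acetate (excess), p-TsOH·H2O (2 mol %), 95 °C, acetone distilled off; (1E,3E) isomer purified by distillation or chromatography
Reagents that add atoms: isopropenyl acetate, CC(=C)OC(C)=O
Why: Acid-catalysed enol acetylation of the enal runs through its dienol (loss of a γ-hydrogen from the acetoxymethyl carbon) and under these equilibrating conditions should favour the isomer with both acetoxy groups trans to the diene backbone, the only isomer that can adopt the s-cis conformation needed in step 2.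

Step 2
Reactants: 2 (1E,3E)-2-methylbuta-1,3-diene-1,4-diyl diacetate; 3 acrolein
Product: 4 (1R,3S,6S)-3,6-diacetoxy-4-methylcyclohex-4-ene-1-carbaldehyde (formyl and both acetoxy groups cis)
Conditions: (5S)-5-benzyl-2,2,3-trimethylimidazolidin-4-one hydrochloride (20 mol %), 3 (3 equiv), MeCN/H2O 95:5, 0 °C to rt
Reagents that add atoms: none
Why: In this organocatalytic asymmetric Diels–Alder reaction the secondary amine activates acrolein as a chiral iminium ion, the 2-methyl group of the diene (its two acetoxy termini cancel electronically) directs the diene carbon next to the methyl-bearing carbon onto the acrolein β-carbon so that methyl and formyl end up 1,4, endo addition to the (E,E)-diene places CHO and both acetoxy groups cis, and the benzyl group of the (5S)-catalyst shields one iminium face so that C1 should form with R configuration.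

Step 3
Reactants: 4 (1R,3S,6S)-3,6-diacetoxy-4-methylcyclohex-4-ene-1-carbaldehyde
Product: 5 (1S,3S,6R)-1-ethenyl-4-methylcyclohex-4-ene-3,6-diyl diacetate (all-cis)
Conditions: Zn, CH2Br2, TiCl4, THF/CH2Cl2, 0 °C to rt
Reagents that add atoms: dibromomethane, BrCBr
Why: The gem-dimetallic methylene reagent of the Takai–Lombardo methylenation is non-basic, so the α-stereocentre C1 should not epimerise, the β-acetoxy group on C6 should not be eliminated, and the two esters should not be attacked.

Step 4
Reactants: 5 (1S,3S,6R)-1-ethenyl-4-methylcyclohex-4-ene-3,6-diyl diacetate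
Product: 6 (1S,3S,6R)-1-ethenyl-4-methylcyclohex-4-ene-3,6-diol (all-cis)
Conditions: K2CO3 (0.2 equiv), MeOH, 0 °C to rt
Reagents that add atoms: none
Why: Carbonate-catalysed methanolysis (transesterification) removes both acetates without breaking a ring C–O bond, so all three stereocentres are retained.

Step 5
Reactants: 6 (1S,3S,6R)-1-ethenyl-4-methylcyclohex-4-ene-3,6-diol
Product: 8 (3aR,4S,7aS)-4-ethenyl-2,2,7-trimethyl-3a,4,5,7a-tetrahydro-1,3-benzodioxole, via transposed cis-5,6-diol 7 (not isolated)
Conditions: Re2O7 (3 mol %), 2,2-dimethoxypropane (5 equiv), CH2Cl2, 0 °C to rt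
Reagents that add atoms: 2,2-dimethoxypropane, COC(C)(C)OC
Why: Perrhenate esters of allylic alcohols undergo reversible suprafacial [3,3] shifts (rhenium-oxo-catalysed 1,3-transposition), so the C3 hydroxyl is delivered to C5 on the same ring face and hence cis to the C6 hydroxyl, and among the equilibrating isomers the cis-5,6-diol with the trisubstituted C3=C4 alkene is drained as its acetonide, whereas shift of the C6 hydroxyl to the tertiary C4 position gives a less stable disubstituted alkene and should remain a minor reversible side channel.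

Step 6
Reactants: 8 (3aR,4S,7aS)-4-ethenyl-2,2,7-trimethyl-3a,4,5,7a-tetrahydro-1,3-benzodioxole; 9 methyl 4-methylpent-3-enoate
Product: 12 cis-1-(3-methylbut-2-en-1-yl)-2-[(3aR,4S,7aS)-2,2,7-trimethyl-3a,4,5,7a-tetrahydro-1,3-benzodioxol-4-yl]cyclopropan-1-ol, via titanacyclopropane 10 (not isolated), via titanium homoenolate 11 (not isolated)
Conditions: Ti(OiPr)4 (1.5 equiv), c-C6H11MgCl (4.5 equiv, added over 2 h), 9 (1.5 equiv), THF, rt; aq NH4Cl work-up
Reagents that add atoms: none
Why: Two equivalents of c-C6H11MgCl convert Ti(OiPr)4 into a cyclohexene complex of divalent titanium (a titanacyclopropane), which trades cyclohexene for the monosubstituted C7=C14 vinyl group of 8 to give 10. The ester carbonyl of 9 inserts into the unhindered Ti–C14 bond (forming C14–C8), methoxide is expelled to leave the β-titanio ketone 11, and its Ti–C7 bond adds to the ketone in a 3-exo-trig closure (forming C7–C8) that builds the cyclopropane ring. This is the Kulinkovich hydroxycyclopropanation in its alkene ligand-exchange form, the closest known reaction type being the coupling of esters with terminal alkenes such as homoallylic ethers. The new stereocentres C7 and C8 are set relative to each other in the ring-closing transition state, where the C9 chain on C8 avoids the titanium alkoxide and ends up cis to the C1 substituent on C7 (hydroxyl trans); the sense relative to C1 is not controlled and need not be, since step 7 erases both centres. The step needs exchange at the vinyl group only and insertion at C14, not C7: the trisubstituted C3=C4 and prenyl alkenes are too hindered to displace cyclohexene from titanium, branching at C7 blocks insertion there, and the C6 acetal oxygen is homoallylic (not allylic) to the vinyl group, so it can assist by coordination without opening a β-alkoxide elimination path.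

Step 7
Reactants: 12 cis-1-(3-methylbut-2-en-1-yl)-2-[(3aR,4S,7aS)-2,2,7-trimethyl-3a,4,5,7a-tetrahydro-1,3-benzodioxol-4-yl]cyclopropan-1-ol
Product: 13 6-methyl-2-[(3aR,4S,7aS)-2,2,7-trimethyl-3a,4,5,7a-tetrahydro-1,3-benzodioxol-4-yl]hepta-1,5-dien-3-one
Conditions: Pd(OAc)2 (10 mol %), pyridine (1 equiv), 3 Å MS, O2 (1 atm), toluene, 80 °C; product used at once
Reagents that add atoms: none
Why: In this oxidative cyclopropanol ring opening a divalent palladium alkoxide undergoes β-carbon elimination at the less substituted C8–C14 bond, the primary alkylpalladium loses the C7 hydride to give the 2-substituted enone, and O2 reoxidises the zerovalent palladium, so both cyclopropane diastereomers converge on 13 while the acetonide keeps the diol out of reach of the oxidant.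

Step 8
Reactants: 13 6-methyl-2-[(3aR,4S,7aS)-2,2,7-trimethyl-3a,4,5,7a-tetrahydro-1,3-benzodioxol-4-yl]hepta-1,5-dien-3-one
Product: 14 (3S)-6-methyl-2-[(3aR,4S,7aS)-2,2,7-trimethyl-3a,4,5,7a-tetrahydro-1,3-benzodioxol-4-yl]hepta-1,5-dien-3-ol
Conditions: (3aR)-1-methyl-3,3-diphenyltetrahydro-1H,3H-pyrrolo[1,2-c][1,3,2]oxazaborole [(R)-Me-CBS, 0.2 equiv], catecholborane (2 equiv), toluene, −78 °C; then MeOH, aq NaHCO3
Reagents that add atoms: none
Why: In the Corey–Bakshi–Shibata reduction the oxazaborolidine binds the carbonyl on the side of the smaller C9 methylene and away from the α-branched alkenyl group C7, so hydride from catecholborane reaches one face only and the (R)-catalyst should set C8 as S under reagent control, while the low temperature suppresses conjugate reduction and hydroboration.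

Step 9
Reactants: 14 (3S)-6-methyl-2-[(3aR,4S,7aS)-2,2,7-trimethyl-3a,4,5,7a-tetrahydro-1,3-benzodioxol-4-yl]hepta-1,5-dien-3-ol
Product: 15 (3S)-6-methyl-2-[(3aR,4S,7aS)-2,2,7-trimethyl-3a,4,5,7a-tetrahydro-1,3-benzodioxol-4-yl]hepta-1,5-dien-3-yl acetate
Conditions: Ac2O, Et3N, 4-(dimethylamino)pyridine (10 mol %), CH2Cl2, 0 °C to rt
Reagents that add atoms: acetic anhydride, CC(=O)OC(C)=O
Why: Nucleophile-catalysed acylation of the secondary allylic alcohol leaves the C8–O bond intact, so C8 keeps its configuration.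

Step 10
Reactants: 15 (3S)-6-methyl-2-[(3aR,4S,7aS)-2,2,7-trimethyl-3a,4,5,7a-tetrahydro-1,3-benzodioxol-4-yl]hepta-1,5-dien-3-yl acetate
Product: 16 (3S)-2-[(1S,5S,6R)-5,6-dihydroxy-4-methylcyclohex-3-en-1-yl]-6-methylhepta-1,5-dien-3-yl acetate
Conditions: AcOH/H2O 4:1, 40 °C
Reagents that add atoms: none
Why: Mild aqueous-acid acetal hydrolysis cleaves the cis-fused isopropylidene group, while the three alkenes and the C8 acetate are not activated towards dilute acetic acid and should persist.

Step 11
Reactants: 16 (3S)-2-[(1S,5S,6R)-5,6-dihydroxy-4-methylcyclohex-3-en-1-yl]-6-methylhepta-1,5-dien-3-yl acetate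
Product: 17 (3S)-2-[(1S,3S,4R,5R,6R)-3,4-epoxy-5,6-dihydroxy-4-methylcyclohexyl]-6-methylhepta-1,5-dien-3-yl acetate (epoxide oxygen cis to both hydroxyls and to the side chain)
Conditions: VO(acac)2 (5 mol %), t-BuOOH (1.5 equiv, in decane), CH2Cl2, 0 °C to rt
Reagents that add atoms: tert-butyl hydroperoxide, CC(C)(C)OO
Why: In the vanadium-catalysed hydroxyl-directed epoxidation the peroxide is delivered within a vanadate ester of the allylic C5 hydroxyl (reinforced by the homoallylic C6 hydroxyl) to the face of C3=C4 on which these hydroxyls lie, which sets C3 and C4 with the epoxide oxygen cis to both, while the prenyl alkene and the acetoxy-deactivated C7=C14 alkene have no allylic hydroxyl and should react far more slowly.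

Step 12
Reactants: 17 (3S)-2-[(1S,3S,4R,5R,6R)-3,4-epoxy-5,6-dihydroxy-4-methylcyclohexyl]-6-methylhepta-1,5-dien-3-yl acetate; 18 angelic acid [(Z)-2-methylbut-2-enoic acid]
Product: 20 (3S)-2-[(1S,3S,4S,5R,6R)-3,4-epoxy-4-methyl-5,6-bis{[(2Z)-2-methylbut-2-enoyl]oxy}cyclohexyl]-6-methylhepta-1,5-dien-3-yl acetate, via angelic 2,4,6-trichlorobenzoic anhydride 19 (not isolated)
Conditions: 18 (6 equiv), 2,4,6-trichlorobenzoyl chloride (6 equiv), Et3N (8 equiv), toluene, rt; then 17, 75 °C
Reagents that add atoms: none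
Why: The Yamaguchi esterification through the mixed 2,4,6-trichlorobenzoic anhydride, run without a nucleophilic catalyst, activates angelic acid without the conjugate addition–elimination that would turn the Z-alkene into the tiglate, both C–O bonds of the diol are retained, and the hydroxyls cannot open the epoxide from within because they are cis to its oxygen.

**Compound list**

1 | (E)-4-acetoxy-2-methylbut-2-enal | CC(=O)OC/C=C(C)/C=O | starting material
2 | (1E,3E)-2-methylbuta-1,3-diene-1,4-diyl diacetate | CC(=O)O/C=C/C(C)=C/OC(C)=O | intermediate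
3 | acrolein | C=CC=O | starting material
4 | (1R,3S,6S)-3,6-diacetoxy-4-methylcyclohex-4-ene-1-carbaldehyde | O=C[C@@H]1C[C@H](OC(C)=O)C(C)=C[C@@H]1OC(C)=O | intermediate
5 | (1S,3S,6R)-1-ethenyl-4-methylcyclohex-4-ene-3,6-diyl diacetate | C=C[C@@H]1C[C@H](OC(C)=O)C(C)=C[C@@H]1OC(C)=O | intermediate
6 | (1S,3S,6R)-1-ethenyl-4-methylcyclohex-4-ene-3,6-diol | C=C[C@@H]1C[C@H](O)C(C)=C[C@@H]1O | intermediate
7 | (1S,5S,6R)-1-ethenyl-4-methylcyclohex-3-ene-5,6-diol (not isolated) | C=C[C@@H]1CC=C(C)[C@H](O)[C@@H]1O | intermediate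
8 | (3aR,4S,7aS)-4-ethenyl-2,2,7-trimethyl-3a,4,5,7a-tetrahydro-1,3-benzodioxole | C=C[C@@H]1CC=C(C)[C@H](OC2(C)C)[C@@H]1O2 | intermediate
9 | methyl 4-methylpent-3-enoate | COC(=O)CC=C(C)C | starting material
10 | 1,1-di(propan-2-yloxy)-2-[(3aR,4R,7aS)-2,2,7-trimethyl-3a,4,5,7a-tetrahydro-1,3-benzodioxol-4-yl]titanacyclopropane (titanium bridging C7 and C14; not isolated) | CC(C)O[Ti]1(OC(C)C)CC1[C@@H]1CC=C(C)[C@H](OC2(C)C)[C@@H]1O2 | intermediate
11 | 6-methyl-1-[methoxybis(propan-2-yloxy)titanio]-1-[(3aR,4R,7aS)-2,2,7-trimethyl-3a,4,5,7a-tetrahydro-1,3-benzodioxol-4-yl]hept-5-en-3-one (titanium on C7, ketone at C8; not isolated) | CO[Ti](OC(C)C)(OC(C)C)C(CC(=O)CC=C(C)C)[C@@H]1CC=C(C)[C@H](OC2(C)C)[C@@H]1O2 | intermediate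
12 | cis-1-(3-methylbut-2-en-1-yl)-2-[(3aR,4S,7aS)-2,2,7-trimethyl-3a,4,5,7a-tetrahydro-1,3-benzodioxol-4-yl]cyclopropan-1-ol (the (7R,8R) isomer is drawn; the (7S,8S) isomer is expected alongside) | O[C@@]3(CC=C(C)C)C[C@@H]3[C@@H]1CC=C(C)[C@H](OC2(C)C)[C@@H]1O2 | intermediate
13 | 6-methyl-2-[(3aR,4S,7aS)-2,2,7-trimethyl-3a,4,5,7a-tetrahydro-1,3-benzodioxol-4-yl]hepta-1,5-dien-3-one | C=C(C(=O)CC=C(C)C)[C@@H]1CC=C(C)[C@H](OC2(C)C)[C@@H]1O2 | intermediate
14 | (3S)-6-methyl-2-[(3aR,4S,7aS)-2,2,7-trimethyl-3a,4,5,7a-tetrahydro-1,3-benzodioxol-4-yl]hepta-1,5-dien-3-ol | C=C([C@H](CC=C(C)C)O)[C@@H]1CC=C(C)[C@H](OC2(C)C)[C@@H]1O2 | intermediate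
15 | (3S)-6-methyl-2-[(3aR,4S,7aS)-2,2,7-trimethyl-3a,4,5,7a-tetrahydro-1,3-benzodioxol-4-yl]hepta-1,5-dien-3-yl acetate | C=C([C@H](CC=C(C)C)OC(C)=O)[C@@H]1CC=C(C)[C@H](OC2(C)C)[C@@H]1O2 | intermediate
16 | (3S)-2-[(1S,5S,6R)-5,6-dihydroxy-4-methylcyclohex-3-en-1-yl]-6-methylhepta-1,5-dien-3-yl acetate | C=C([C@H](CC=C(C)C)OC(C)=O)[C@@H]1CC=C(C)[C@H](O)[C@@H]1O | intermediate
17 | (3S)-2-[(1S,3S,4R,5R,6R)-3,4-epoxy-5,6-dihydroxy-4-methylcyclohexyl]-6-methylhepta-1,5-dien-3-yl acetate | C=C([C@H](CC=C(C)C)OC(C)=O)[C@@H]1C[C@@H]2O[C@]2(C)[C@H](O)[C@@H]1O | intermediate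
18 | angelic acid, (Z)-2-methylbut-2-enoic acid | C/C=C(/C)C(=O)O | starting material
19 | angelic 2,4,6-trichlorobenzoic anhydride (not isolated) | C/C=C(/C)C(=O)OC(=O)c1c(Cl)cc(Cl)cc1Cl | intermediate
20 | (3S)-2-[(1S,3S,4S,5R,6R)-3,4-epoxy-4-methyl-5,6-bis{[(2Z)-2-methylbut-2-enoyl]oxy}cyclohexyl]-6-methylhepta-1,5-dien-3-yl acetate | C=C([C@H](CC=C(C)C)OC(C)=O)[C@@H]1C[C@@H]2O[C@]2(C)[C@H](OC(=O)/C(C)=C\C)[C@@H]1OC(=O)/C(C)=C\C | target

**Step count.** Total: 12 steps. Longest linear sequence: 12 steps (1 to 20); compounds 3, 9 and 18 enter as purchased.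

**Steps most likely to fail**

1. Step 6. What may go wrong: ligand exchange into the α-branched vinyl group is outpaced by reaction of the cyclohexene–titanium species with the ester, or by enolisation of the β,γ-unsaturated ester, so that little cyclopropanol forms. The fallback sets out from 8 and returns at 13.
   - Wacker oxidation of the vinyl group (PdCl2, CuCl, O2, DMF/H2O) should give the methyl ketone 1-[(3aR,4R,7aS)-2,2,7-trimethyl-3a,4,5,7a-tetrahydro-1,3-benzodioxol-4-yl]ethan-1-one F1.
   - Kinetic enolisation on the methyl side (KN(SiMe3)2, PhNTf2, THF, −78 °C) should give the enol triflate 1-[(3aR,4R,7aS)-2,2,7-trimethyl-3a,4,5,7a-tetrahydro-1,3-benzodioxol-4-yl]ethenyl trifluoromethanesulfonate F2.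
   - Nozaki–Hiyama–Kishi coupling (CrCl2, NiCl2 2 mol %, DMF) with 4-methylpent-3-enal F3, made by Dess–Martin oxidation of purchased 4-methylpent-3-en-1-ol, forms the C7–C8 bond and should give 6-methyl-2-[(3aR,4S,7aS)-2,2,7-trimethyl-3a,4,5,7a-tetrahydro-1,3-benzodioxol-4-yl]hepta-1,5-dien-3-ol as a mixture of C8 epimers F4.
   - Dess–Martin oxidation converges both epimers on ketone 13, from which steps 8 to 12 follow unchanged.

2. Step 5. What may go wrong: the C6 hydroxyl, which is also allylic, shifts to the tertiary C4 position and that diol is trapped instead, or acid-promoted loss of water leads towards an aromatic ring. The fallback sets out from 6 and returns at 7, then 8; it lets the C4 methyl group, not a hydroxyl, decide the regiochemistry.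
   - Hydroxyl-directed epoxidation of 6 (VO(acac)2, t-BuOOH, CH2Cl2) should give the all-cis 4,5-epoxy-1-ethenyl-4-methylcyclohexane-3,6-diol F5.
   - Acetylation (Ac2O, pyridine) gives the all-cis 4,5-epoxy-1-ethenyl-4-methylcyclohexane-3,6-diyl diacetate F6.
   - Cp2TiCl (from Cp2TiCl2 and Zn, THF, rt) should open the epoxide homolytically at the tertiary carbon C4. A second equivalent of the trivalent titanium reagent captures the radical, and the C4 organotitanium expels the neighbouring C3 acetate. The C5–O bond of the epoxide is untouched and stays cis to C6, giving (1S,5S,6R)-6-acetoxy-1-ethenyl-4-methylcyclohex-3-en-5-ol F7.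
   - K2CO3 in MeOH then gives diol 7, which is isolated here, and 2,2-dimethoxypropane with pyridinium p-toluenesulfonate closes acetonide 8.

3. Step 12. What may go wrong: Z-to-E isomerisation of the angeloyl group during activation, or incomplete acylation of the hindered C5 hydroxyl next to the quaternary epoxide carbon. The fallback sets out from 17 and ends at 20.
   - Both hydroxyls are acylated with 2-[bis(2,2,2-trifluoroethoxy)phosphoryl]propanoic acid (1-ethyl-3-(3-dimethylaminopropyl)carbodiimide hydrochloride, 4-(dimethylamino)pyridine, CH2Cl2) to give the 5,6-bis{2-[bis(2,2,2-trifluoroethoxy)phosphoryl]propanoate} of 17 F8.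
   - A double Still–Gennari olefination with acetaldehyde (KN(SiMe3)2, 18-crown-6, THF, −78 °C) then builds both Z-configured 2-methylbut-2-enoates on the molecule and should deliver 20 without exposing a preformed angelate to acylation conditions.

**Further compounds**

F1 | step 6 | 1-[(3aR,4R,7aS)-2,2,7-trimethyl-3a,4,5,7a-tetrahydro-1,3-benzodioxol-4-yl]ethan-1-one | CC(=O)[C@@H]1CC=C(C)[C@H](OC2(C)C)[C@@H]1O2
F2 | step 6 | 1-[(3aR,4R,7aS)-2,2,7-trimethyl-3a,4,5,7a-tetrahydro-1,3-benzodioxol-4-yl]ethenyl trifluoromethanesulfonate | C=C(OS(=O)(=O)C(F)(F)F)[C@@H]1CC=C(C)[C@H](OC2(C)C)[C@@H]1O2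
F3 | step 6 | 4-methylpent-3-enal | CC(C)=CCC=O
F4 | step 6 | 6-methyl-2-[(3aR,4S,7aS)-2,2,7-trimethyl-3a,4,5,7a-tetrahydro-1,3-benzodioxol-4-yl]hepta-1,5-dien-3-ol, mixture of C8 epimers | C=C(C(O)CC=C(C)C)[C@@H]1CC=C(C)[C@H](OC2(C)C)[C@@H]1O2
F5 | step 5 | all-cis 4,5-epoxy-1-ethenyl-4-methylcyclohexane-3,6-diol | C=C[C@@H]1C[C@H](O)[C@]2(C)O[C@@H]2[C@@H]1O
F6 | step 5 | all-cis 4,5-epoxy-1-ethenyl-4-methylcyclohexane-3,6-diyl diacetate | C=C[C@@H]1C[C@H](OC(C)=O)[C@]2(C)O[C@@H]2[C@@H]1OC(C)=O
F7 | step 5 | (1S,5S,6R)-6-acetoxy-1-ethenyl-4-methylcyclohex-3-en-5-ol | C=C[C@@H]1CC=C(C)[C@H](O)[C@@H]1OC(C)=O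
F8 | step 12 | 5,6-bis{2-[bis(2,2,2-trifluoroethoxy)phosphoryl]propanoate} of 17 | C=C([C@H](CC=C(C)C)OC(C)=O)[C@@H]1C[C@@H]2O[C@]2(C)[C@H](OC(=O)C(C)P(=O)(OCC(F)(F)F)OCC(F)(F)F)[C@@H]1OC(=O)C(C)P(=O)(OCC(F)(F)F)OCC(F)(F)F
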